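## The problem

The target is two separate cyclohexanes joined only by a two-carbon bridge. Lower-case locants denote atoms here: ring A is C-a1 (CHOH), C-a2 (C(CH3)OH), C-a3, C-a4, C-a5 (CH-isopropenyl), C-a6 (CH bearing the bridge); ring B is C-b1 (C(CH3)OH), C-b2 (CHBr), C-b3, C-b4 (CH bearing the bridge), C-b5, C-b6; the bridge is C-x1 (CH2 on C-a6) and C-x2 (the 1,1-disubstituted alkene carbon on C-b4, with its exocyclic CH2). Because the rings are not fused, neither can relay stereochemistry to the other, so the four contiguous centres of ring A (a1 R, a2 R, a5 S, a6 R) and the three of ring B (b1 S, b2 R, b4 R) must each be set in the absolute sense. On ring A the a5 isopropenyl group and the a6 side chain are trans-diequatorial and lock the chair, so they can steer the a1/a2 trans-diaxial diol (secondary a1-OH cis to the side chain, tertiary a2-OH), provided the C-a1=C-a2 alkene is oxidised from the right face and opened at the right carbon. Ring B carries a cis-bromohydrin (equatorial Br, axial OH, equatorial CH3) with both heteroatoms cis to the C-b4 substituent. Anti addition to an alkene cannot give it; an α-bromoketone plus a methyl nucleophile can, and C-b4 has no useful thermodynamic bias. The secondary bromide beside the tertiary carbinol will not survive a free alkoxide (semipinacol ring contraction), strong hot base or halophilic Lewis acids, and the three exocyclic-type alkenes compete for electrophilic oxidants and isomerise in strong acid. The enabling feature is that C-x1–C-x2 with its methylene is the branched 1,4-diene motif left by an alkyne–alkene ene coupling at a terminal alkyne on C-b4. The ene partner then ends as the diene C-a6=C-a1–C-a2(CH3)=C-a3, whose [4+2] union with an acrylate (C-a5=C-a4) is ring A.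

## Retrosynthesis

**Diol and silyl ether (23 ⇐ 22 ⇐ 21 ⇐ 20).** The C-b1 hydroxyl of the target 23 is unmasked last from triethylsilyl ether 22, so that no step before it meets an alkoxide next to the bromide. The two C–O bonds at C-a1 and C-a2 are cut back to epoxide 21 and then to the ring alkene of 20. Hydrolysis is preferred over syn-dihydroxylation plus inversion because the locked chair delivers the trans-diaxial diol directly. Of the two possible epoxides, only the one cis to the side chain opens at the tertiary carbon in the diaxial sense, so the forward epoxidation must be reagent-controlled in face and must leave two 1,1-disubstituted alkenes alone.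

**Isopropenyl group (20 ⇐ 19 ⇐ 18 ⇐ 17 ⇐ 16).** The isopropenyl methylene is cut to the trans methyl ketone 19 (Wittig), which comes by epimerisation from cis ketone 18, made from thioester 17 and hence from imide 16. Going through the ketone, rather than adding two methyl groups to an ester and dehydrating, avoids isopropylidene isomers and gives an enolisable centre at C-a5 for the cis-to-trans correction. The cost is that this correction is thermodynamic and may need one recycle.

**Key disconnection (16 ⇐ 15 ⇐ 10 + 14 + 13; 13 ⇐ 11 + 12).** Three skeletal bonds are cut: C-a6–C-a5 and C-a4–C-a3 by a retro-Diels–Alder reaction to triene 15 and acrylimide 13, and C-x1–C-x2 by a retro-ene reaction to alkyne 10 and 2-methylpenta-1,4-diene 14. The neighbouring choice, joining two finished rings at C-x1, would need an sp3–sp2 coupling at a β-branched carbon and a separate synthesis of ring A. Here ring A, the bridge and the exocyclic methylene come from a commodity diene and an auxiliary-bound acrylate (13 from oxazolidinone 11 and acryloyl chloride 12). The forward step must deliver the branched ene isomer and one face of the dienophile; the cis relationship at C-a5 is accepted and repaired later.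

**Alkyne (10 ⇐ 9 ⇐ 8 ⇐ 7 ⇐ 6).** The alkyne carbon is cut from the aldehyde 8, the open form of lactol 7, which is the half-reduced lactone 6; silylation of hydroxy alkyne 9 gives 10. A triethylsilyl ether is chosen over a trimethylsilyl ether because carbonate in methanol, thiolate, cuprate and ylide all lie ahead.

**C-b4 through a bicyclic lactone (6 ⇐ 5 ⇐ 4 ⇐ 3).** The lactone C–O bond is cut to hydroxy acid 4 (from ester 3). A 2-oxabicyclo[2.2.2]octanone can only exist with the carboxyl carbon and the C-b1 oxygen cis, and the activated acid can lose its C-b4 configuration through ketene 5, so both C-b4 epimers funnel into 6. Simple base equilibration of an ester or aldehyde at C-b4 was rejected: the conformational preferences of those groups are small and the second chair is accessible, so the preference would be slight.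

**Bromohydrin (3 ⇐ 2 ⇐ 1).** The C-b1 methyl bond is cut to α-bromoketone 2, and the C–Br bond to the achiral keto ester 1. Addition of a methyl nucleophile anti to bromine gives the cis-bromohydrin that no alkene anti-addition can provide. The absolute configuration then rests on one catalyst-controlled bromination of a symmetric ketone, whose C-b2 centre is relayed to C-b1 (step 2) and C-b4 (step 4).

## Roads not taken

**Alternative 1:** The cut is at C-a6–C-x1 and C-x1–C-x2, with a formaldehyde-level carbon inserted between the enolisable ring A ketone A2 and the ring B alkenylboronate A3. In one flask A2 would be aminomethylated with the iminium salt A4, the Mannich base eliminated to the α-methylene ketone, and A3 added in a [RhCl(cod)]2-catalysed conjugate addition to give coupled ketone A1.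
- Merits: it is highly convergent. A2 has only one enolisable α-carbon, its C-a2 and C-a5 centres can be taken from a terpene precursor, C-a6 is set by protonation to the equatorial isomer, and the C-a1 carbinol would come from a bulky-hydride reduction instead of an epoxide opening.
- Weak points: rhodium additions of hindered 1,1-disubstituted alkenylboronates to exo-methylene ketones are less secure than aryl additions. The methylene ketone dimerises readily, and three mutually awkward media share one flask. A3 still has to be made from the same alkyne by a Markovnikov borylation, so the branched-regiochemistry question reappears one step earlier.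
- Comparison: for ring A stereochemistry this road is probably safer than the chosen one. The chosen plan sets against it a ring A built from commodity chemicals, no branched alkenyl metal, and the bridge, the methylene and the ring in one operation.

**Alternative 2:** The cut is through ring B (C-b4–C-b3 and C-b5–C-b6). A chiral oxazaborolidinium bis(trifluoromethanesulfonyl)imide would catalyse the Diels–Alder reaction of silyloxydiene A7 with the ring A vinyl ketone A6, giving the silyl enol ether A5 with a ketone at C-x2.
- Merits: C-b4 is set by the catalyst, and the enol ether is regiodefined for bromination at C-b2. On C-b4 this is better than the chosen plan, which relays the configuration through the bromide and a lactone.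
- Weak points: electrophilic bromination of such an enol ether is expected to be axial, placing bromine trans to the C-b4 substituent, whereas the target needs cis. The methyl addition would have to distinguish the ring ketone from the C-x2 ketone, or follow a methylenation that then exposes an alkene to the brominating agent. All of this comes late, on a fully elaborated and sensitive ring A, after a long linear sequence to A6.
- Comparison: the chosen plan does the delicate bromohydrin chemistry first, on a simple ester, where it can be optimised and corrected.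

**Alternative 3:** The cut is at C-a1–C-a6 and C-a4–C-a5. A [Cu((R,R)-t-Bu-box)](SbF6)2-catalysed endo Diels–Alder reaction of dienyl acetate A9 with dienoyl imide A10 would give A8.
- Merits: three ring A centres are set in one catalytic step. The endo rule puts the C-a1 acetate cis to the C-a6 carbonyl, the (E)-dienophile puts C-a5 trans to C-a6, and no auxiliary or epimerisation is needed. With the C-a1 oxygen already in place, the epoxide-opening question of the chosen plan disappears. In ring A stereocontrol this road is better.
- Weak points: A10 is a β-alkenyl, cross-conjugated dienophile that is itself a diene and is far less reactive than an acrylimide toward a modestly reactive acyloxydiene. The tertiary C-a2 carbinol still needs a face- and site-selective hydration beside an isopropenyl group. The bridge needs two further C–C bond constructions, including an sp3–sp2 coupling at a β-branched carbon.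
- Comparison: the chosen plan sets against the better stereocontrol the fact that the bridge and its methylene are formed in the ring-forming operation itself.

Key step: step 9

Remarks on the chemistry (assumptions):
- The enantiomer of the imidazolidine catalyst that proves to give the (3R)-bromide is used in step 1.
- The facial sense of the step 14 epoxidation is assigned from the spiro transition-state model for 1-substituted cyclohexenes; the enantiomeric ketone catalyst is the remedy if the sense or the substrate bias proves opposite.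

## Route

Step 1
Reactants: 1 ethyl 4-oxocyclohexane-1-carboxylate
Product: 2 ethyl (3R)-3-bromo-4-oxocyclohexane-1-carboxylate (mixture of C1 epimers)
Conditions: trans-4,5-diphenylimidazolidine (20 mol %; enantiomer chosen for the 3R configuration of 2), PhCO2H (20 mol %), 4,4-dibromo-2,6-di-tert-butylcyclohexa-2,5-dien-1-one, THF, −30 °C; cold filtration, used at once
Reagents that add atoms: 4,4-dibromo-2,6-di-tert-butylcyclohexa-2,5-dien-1-one, O=C1C(C(C)(C)C)=CC(Br)(Br)C=C1C(C)(C)C
Why: Enamine-catalysed asymmetric α-bromination: the C2-symmetric imidazolidine forms the enamine of 1 and shields one face of the nucleophilic carbon, so C3 should be set as (R) by the catalyst; bromine is expected to arrive axially (mainly trans to the ester), but C1 is not relied on because it is erased and reset in step 4. The bromoketone is taken on without delay because enolisation or bromide exchange would erode C3.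

Step 2
Reactants: 2 ethyl (3R)-3-bromo-4-oxocyclohexane-1-carboxylate
Product: 3 ethyl (3R,4S)-3-bromo-4-hydroxy-4-methylcyclohexane-1-carboxylate (mixture of C1 epimers)
Conditions: MeMgBr, CeCl3, THF, −78 °C; aq. NH4Cl at −78 °C
Reagents that add atoms: methylmagnesium bromide, C[Mg]Br
Why: Organocerium 1,2-addition: the methylcerium reagent should attack the ketone much faster than the ester without enolising the α-bromoketone, and it approaches anti to the C–Br bond (Felkin–Anh polar model), which places OH cis to Br and sets C4 as (S) from C3. The cold quench keeps the halohydrin alkoxide from semipinacol rearrangement.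

Step 3
Reactants: 3 ethyl (3R,4S)-3-bromo-4-hydroxy-4-methylcyclohexane-1-carboxylate
Product: 4 (3R,4S)-3-bromo-4-hydroxy-4-methylcyclohexane-1-carboxylic acid (mixture of C1 epimers)
Conditions: LiOH, THF/H2O, 0 °C to rt; then 1 M HCl to pH 3
Reagents that add atoms: lithium hydroxide, [Li+].[OH-]
Why: Saponification of the ethyl ester; the cis-bromohydrin has no anti-periplanar O/Br pair, so no epoxide can form, and the hindered secondary bromide should not be displaced by cold aqueous hydroxide.

Step 4
Reactants: 4 (3R,4S)-3-bromo-4-hydroxy-4-methylcyclohexane-1-carboxylic acid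
Product: 6 (1S,4R,6R)-6-bromo-1-methyl-2-oxabicyclo[2.2.2]octan-3-one, via cyclohexylidene ketene 5 (not isolated)
Conditions: 2-chloro-1-methylpyridinium iodide, Et3N, MeCN (high dilution), reflux
Reagents that add atoms: none
Why: Mukaiyama lactonisation made stereoconvergent: the acyloxypyridinium salt of the epimer that cannot reach the hydroxyl loses its α-proton to Et3N to give ketene 5 (as cyclohexanecarbonyl derivatives do with tertiary amines), which erases C1 of 4. The tertiary hydroxyl then adds across the ring, and since the bicyclo[2.2.2] lactone can only form with carboxyl carbon and oxygen cis, C-b4 (C4 of 6) should be set as (R) by the C-b1 oxygen; high dilution suppresses ketene dimerisation.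

Step 5
Reactants: 6 (1S,4R,6R)-6-bromo-1-methyl-2-oxabicyclo[2.2.2]octan-3-one
Product: 7 (1S,4R,6R)-6-bromo-1-methyl-2-oxabicyclo[2.2.2]octan-3-ol (lactol, both anomers)
Conditions: i-Bu2AlH (1.1 equiv), CH2Cl2, −78 °C
Reagents that add atoms: none
Why: Partial reduction of a lactone with i-Bu2AlH; the aluminium hemiacetal is stable at −78 °C and should give the lactol on hydrolysis, with the bromide and both bridgehead centres untouched.

Step 6
Reactants: 7 (1S,4R,6R)-6-bromo-1-methyl-2-oxabicyclo[2.2.2]octan-3-ol
Product: 9 (1S,2R,4R)-2-bromo-4-ethynyl-1-methylcyclohexan-1-ol, via hydroxy aldehyde 8 (not isolated)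
Conditions: dimethyl (1-diazo-2-oxopropyl)phosphonate, K2CO3, MeOH, 0 °C to rt
Reagents that add atoms: dimethyl (1-diazo-2-oxopropyl)phosphonate, COP(=O)(OC)C(=[N+]=[N-])C(C)=O
Why: Seyferth–Gilbert homologation in the Ohira–Bestmann form: the strained lactol opens to aldehyde 8, which reacts with the diazomethylphosphonate anion and gives the alkyne by 1,2-hydrogen shift of the alkylidene carbene. The lactol keeps the free aldehyde concentration low and homologation of an α-branched aldehyde is normally faster than its enolisation, so C-b4 should be retained.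

Step 7
Reactants: 9 (1S,2R,4R)-2-bromo-4-ethynyl-1-methylcyclohexan-1-ol
Product: 10 {[(1S,2R,4R)-2-bromo-4-ethynyl-1-methylcyclohexyl]oxy}triethylsilane
Conditions: Et3SiOTf, 2,6-lutidine, CH2Cl2, 0 °C
Reagents that add atoms: triethylsilyl trifluoromethanesulfonate, CC[Si](CC)(CC)OS(=O)(=O)C(F)(F)F
Why: Silylation of a hindered tertiary alcohol with a silyl triflate and a non-nucleophilic base; the triethylsilyl ether blocks alkoxide formation next to the bromide and should survive methoxide, thiolate, cuprate and ylide.

Step 8
Reactants: 11 (4S)-4-benzyl-1,3-oxazolidin-2-one; 12 acryloyl chloride (prop-2-enoyl chloride)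
Product: 13 (4S)-4-benzyl-3-(prop-2-enoyl)-1,3-oxazolidin-2-one
Conditions: MeMgBr, THF, 0 °C; then 12, −78 to 0 °C
Reagents that add atoms: none
Why: N-Acylation of the bromomagnesium salt of the oxazolidinone; the magnesium counter-ion avoids the anionic polymerisation of the acryloyl group that the lithium salt provokes.

Step 9
Reactants: 10 {[(1S,2R,4R)-2-bromo-4-ethynyl-1-methylcyclohexyl]oxy}triethylsilane; 14 2-methylpenta-1,4-diene; 13 (4S)-4-benzyl-3-(prop-2-enoyl)-1,3-oxazolidin-2-one
Product: 16 (4S)-4-benzyl-3-[(1R,2S)-2-{2-[(1R,3R,4S)-3-bromo-4-methyl-4-(triethylsilyloxy)cyclohexyl]prop-2-en-1-yl}-4-methylcyclohex-3-ene-1-carbonyl]-1,3-oxazolidin-2-one, via branched triene 15 (not isolated)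
Conditions: [CpRu(MeCN)3]PF6 (10 mol %), 14 (3 equiv), acetone, rt; evaporate; then 13 (2 equiv), Et2AlCl (2.8 equiv), CH2Cl2, −78 to −40 °C
Reagents that add atoms: none
Why: A ruthenium alkyne–alkene (Alder-ene) coupling is followed in the same flask by an auxiliary-controlled Lewis-acid Diels–Alder reaction. Cationic CpRu binds alkyne 10 and the monosubstituted alkene of 14 and closes a ruthenacyclopentene with the new C-x1–C-x2 bond at the substituted alkyne carbon; β-hydride elimination of the doubly allylic hydrogen and reductive elimination should give the branched triene 15 with an (E)-1,3-diene. The closest known reaction types are the coupling of terminal alkynes with terminal alkenes to branched 1,4-dienes at [CpRu(MeCN)3]PF6 and the Et2AlCl-promoted cycloadditions of N-acryloyl oxazolidinones with acyclic dienes. After removal of acetone, Et2AlCl turns 13 into its cationic aluminium chelate and ring A closes by a concerted endo [4+2] cycloaddition that forms C-a6–C-a5 and C-a4–C-a3. The 1-alkyl and 3-methyl groups of the diene both put the largest HOMO coefficient on C-a3, so the acrylate β-carbon (C-a4) bonds there and the regiochemistry is not in doubt. C-a6 is set by the 4-benzyl group, which shields one face of the s-cis chelated acrylimide so that the diene adds to the other (2S in 16); C-a5 follows from the endo transition state (cis, 1R) and is corrected in step 12. The step needs branched regioselectivity in the ene coupling, which is usual for terminal alkynes at cationic CpRu but must be checked for this α-branched case, and it needs the 1,1-disubstituted alkenes and the hindered bromide to stay spectators, which their low reactivity at −78 °C should secure.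

Step 10
Reactants: 16 (4S)-4-benzyl-3-[(1R,2S)-2-{2-[(1R,3R,4S)-3-bromo-4-methyl-4-(triethylsilyloxy)cyclohexyl]prop-2-en-1-yl}-4-methylcyclohex-3-ene-1-carbonyl]-1,3-oxazolidin-2-one
Product: 17 S-ethyl (1R,2S)-2-{2-[(1R,3R,4S)-3-bromo-4-methyl-4-(triethylsilyloxy)cyclohexyl]prop-2-en-1-yl}-4-methylcyclohex-3-ene-1-carbothioate
Conditions: EtSH, n-BuLi, THF, −78 to 0 °C
Reagents that add atoms: ethanethiol, CCS
Why: Thiolysis of the N-acyl oxazolidinone with lithium ethanethiolate; the soft thiolate should cleave the hindered imide at the exocyclic carbonyl, auxiliary 11 is recovered, and the equatorial neopentyl-type bromide resists substitution at 0 °C.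

Step 11
Reactants: 17 S-ethyl (1R,2S)-2-{2-[(1R,3R,4S)-3-bromo-4-methyl-4-(triethylsilyloxy)cyclohexyl]prop-2-en-1-yl}-4-methylcyclohex-3-ene-1-carbothioate
Product: 18 1-[(1R,2S)-2-{2-[(1R,3R,4S)-3-bromo-4-methyl-4-(triethylsilyloxy)cyclohexyl]prop-2-en-1-yl}-4-methylcyclohex-3-en-1-yl]ethan-1-one (cis ketone)
Conditions: Me2CuLi (from MeLi and CuI), Et2O, −78 °C
Reagents that add atoms: lithium dimethylcuprate, [Li+].C[Cu-]C
Why: Acylation of a Gilman cuprate by a thioester; Me2CuLi should give the methyl ketone without over-addition at −78 °C, where the secondary bromide and the alkenes are inert.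

Step 12
Reactants: 18 1-[(1R,2S)-2-{2-[(1R,3R,4S)-3-bromo-4-methyl-4-(triethylsilyloxy)cyclohexyl]prop-2-en-1-yl}-4-methylcyclohex-3-en-1-yl]ethan-1-one
Product: 19 1-[(1S,2S)-2-{2-[(1R,3R,4S)-3-bromo-4-methyl-4-(triethylsilyloxy)cyclohexyl]prop-2-en-1-yl}-4-methylcyclohex-3-en-1-yl]ethan-1-one (trans ketone)
Conditions: NaOMe (0.2 equiv), MeOH/THF, rt
Reagents that add atoms: none
Why: Base-mediated epimerisation through the enolate; the trans isomer with both ring substituents pseudo-equatorial should be favoured, which sets C-a5 relative to C-a6, and residual cis ketone is separated and resubmitted.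

Step 13
Reactants: 19 1-[(1S,2S)-2-{2-[(1R,3R,4S)-3-bromo-4-methyl-4-(triethylsilyloxy)cyclohexyl]prop-2-en-1-yl}-4-methylcyclohex-3-en-1-yl]ethan-1-one
Product: 20 {[(1S,2R,4R)-2-bromo-1-methyl-4-(3-[(1S,6S)-3-methyl-6-(prop-1-en-2-yl)cyclohex-2-en-1-yl]prop-1-en-2-yl)cyclohexyl]oxy}triethylsilane
Conditions: Ph3PCH3Br, KOt-Bu, THF, 0 °C to rt
Reagents that add atoms: methyltriphenylphosphonium bromide, C[P+](c1ccccc1)(c1ccccc1)c1ccccc1.[Br-]
Why: Wittig methylenation of a methyl ketone; the basic medium can only move C-a5 further toward the trans arrangement, and the silyl ether keeps the bromohydrin oxygen from becoming an alkoxide.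

Step 14
Reactants: 20 {[(1S,2R,4R)-2-bromo-1-methyl-4-(3-[(1S,6S)-3-methyl-6-(prop-1-en-2-yl)cyclohex-2-en-1-yl]prop-1-en-2-yl)cyclohexyl]oxy}triethylsilane
Product: 21 {[(1S,2R,4R)-2-bromo-1-methyl-4-(3-[(1R,2R,3S,6S)-6-methyl-3-(prop-1-en-2-yl)-7-oxabicyclo[4.1.0]heptan-2-yl]prop-1-en-2-yl)cyclohexyl]oxy}triethylsilane (epoxide oxygen cis to the C-a6 side chain, trans to isopropenyl)
Conditions: 1,2:4,5-di-O-isopropylidene-β-D-erythro-2,3-hexodiulo-2,6-pyranose (30 mol %), Oxone (2KHSO5·KHSO4·K2SO4), K2CO3, Bu4NHSO4, MeCN–CH2(OMe)2–aq. Na2B4O7 buffer (pH 10.5), 0 °C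
Reagents that add atoms: potassium peroxymonosulfate, [K+].[O-]S(=O)(=O)OO
Why: Shi epoxidation: the electrophilic chiral dioxirane should select the trisubstituted ring alkene over the two 1,1-disubstituted ones, and by the spiro transition-state model the D-fructose-derived ketone is expected to deliver oxygen to the face of C-a1=C-a2 that carries the side chain, setting C-a1 (R) and C-a2 (S). Reagent control is used because this is the epoxide for which Markovnikov and trans-diaxial opening coincide.

Step 15
Reactants: 21 {[(1S,2R,4R)-2-bromo-1-methyl-4-(3-[(1R,2R,3S,6S)-6-methyl-3-(prop-1-en-2-yl)-7-oxabicyclo[4.1.0]heptan-2-yl]prop-1-en-2-yl)cyclohexyl]oxy}triethylsilane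
Product: 22 (1R,2R,3R,4S)-3-{2-[(1R,3R,4S)-3-bromo-4-methyl-4-(triethylsilyloxy)cyclohexyl]prop-2-en-1-yl}-1-methyl-4-(prop-1-en-2-yl)cyclohexane-1,2-diol
Conditions: HClO4 (cat.), THF/H2O (3:1), 0 °C
Reagents that add atoms: water, O
Why: Acid-catalysed epoxide hydrolysis under Fürst–Plattner control: water should attack the tertiary C-a2 anti to the epoxide oxygen through a chair-like transition state held by the two equatorial substituents, giving the trans-diaxial diol with inversion at C-a2 (now R) and retention at C-a1 (R). Dilute acid at 0 °C should leave the exocyclic alkenes and the silyl ether largely untouched.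

Step 16
Reactants: 22 (1R,2R,3R,4S)-3-{2-[(1R,3R,4S)-3-bromo-4-methyl-4-(triethylsilyloxy)cyclohexyl]prop-2-en-1-yl}-1-methyl-4-(prop-1-en-2-yl)cyclohexane-1,2-diol
Product: 23 (1R,2R,3R,4S)-3-{2-[(1R,3R,4S)-3-bromo-4-hydroxy-4-methylcyclohexyl]prop-2-en-1-yl}-1-methyl-4-(prop-1-en-2-yl)cyclohexane-1,2-diol
Conditions: HF·pyridine, pyridine, THF, 0 °C to rt
Reagents that add atoms: none
Why: Fluoride-mediated cleavage of the tertiary triethylsilyl ether under buffered, non-basic conditions, so that no alkoxide forms next to the bromide; alkenes, diol and bromide are inert to HF·pyridine.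

## Compound list

1 | ethyl 4-oxocyclohexane-1-carboxylate | CCOC(=O)C1CCC(=O)CC1 | starting material
2 | ethyl (3R)-3-bromo-4-oxocyclohexane-1-carboxylate (mixture of C1 epimers) | CCOC(=O)C1CCC(=O)[C@H](Br)C1 | intermediate
3 | ethyl (3R,4S)-3-bromo-4-hydroxy-4-methylcyclohexane-1-carboxylate (mixture of C1 epimers) | CCOC(=O)C1CC[C@](C)(O)[C@H](Br)C1 | intermediate
4 | (3R,4S)-3-bromo-4-hydroxy-4-methylcyclohexane-1-carboxylic acid (mixture of C1 epimers) | OC(=O)C1CC[C@](C)(O)[C@H](Br)C1 | intermediate
5 | [(3R,4S)-3-bromo-4-hydroxy-4-methylcyclohexylidene]methanone (ketene) | O=C=C1CC[C@](C)(O)[C@H](Br)C1 | intermediate (not isolated)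
6 | (1S,4R,6R)-6-bromo-1-methyl-2-oxabicyclo[2.2.2]octan-3-one | O=C1[C@@H]2CC[C@](C)(O1)[C@H](Br)C2 | intermediate
7 | (1S,4R,6R)-6-bromo-1-methyl-2-oxabicyclo[2.2.2]octan-3-ol (both anomers) | OC1[C@@H]2CC[C@](C)(O1)[C@H](Br)C2 | intermediate
8 | (1R,3R,4S)-3-bromo-4-hydroxy-4-methylcyclohexane-1-carbaldehyde | O=C[C@@H]1CC[C@](C)(O)[C@H](Br)C1 | intermediate (not isolated)
9 | (1S,2R,4R)-2-bromo-4-ethynyl-1-methylcyclohexan-1-ol | C#C[C@@H]1CC[C@](C)(O)[C@H](Br)C1 | intermediate
10 | {[(1S,2R,4R)-2-bromo-4-ethynyl-1-methylcyclohexyl]oxy}triethylsilane | C#C[C@@H]1CC[C@](C)(O[Si](CC)(CC)CC)[C@H](Br)C1 | intermediate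
11 | (4S)-4-benzyl-1,3-oxazolidin-2-one | O=C1N[C@@H](Cc2ccccc2)CO1 | starting material
12 | acryloyl chloride | C=CC(=O)Cl | starting material
13 | (4S)-4-benzyl-3-(prop-2-enoyl)-1,3-oxazolidin-2-one | C=CC(=O)N1[C@@H](Cc2ccccc2)COC1=O | intermediate
14 | 2-methylpenta-1,4-diene | C=CCC(C)=C | starting material
15 | {[(1S,2R,4R)-2-bromo-1-methyl-4-[(4E)-6-methylhepta-1,4,6-trien-2-yl]cyclohexyl]oxy}triethylsilane | C=C(C/C=C/C(C)=C)[C@@H]1CC[C@](C)(O[Si](CC)(CC)CC)[C@H](Br)C1 | intermediate (not isolated)
16 | (4S)-4-benzyl-3-[(1R,2S)-2-{2-[(1R,3R,4S)-3-bromo-4-methyl-4-(triethylsilyloxy)cyclohexyl]prop-2-en-1-yl}-4-methylcyclohex-3-ene-1-carbonyl]-1,3-oxazolidin-2-one | C=C(C[C@@H]1[C@H](C(=O)N2[C@@H](Cc3ccccc3)COC2=O)CCC(C)=C1)[C@@H]1CC[C@](C)(O[Si](CC)(CC)CC)[C@H](Br)C1 | intermediate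
17 | S-ethyl (1R,2S)-2-{2-[(1R,3R,4S)-3-bromo-4-methyl-4-(triethylsilyloxy)cyclohexyl]prop-2-en-1-yl}-4-methylcyclohex-3-ene-1-carbothioate | C=C(C[C@@H]1[C@H](C(=O)SCC)CCC(C)=C1)[C@@H]1CC[C@](C)(O[Si](CC)(CC)CC)[C@H](Br)C1 | intermediate
18 | 1-[(1R,2S)-2-{2-[(1R,3R,4S)-3-bromo-4-methyl-4-(triethylsilyloxy)cyclohexyl]prop-2-en-1-yl}-4-methylcyclohex-3-en-1-yl]ethan-1-one | C=C(C[C@@H]1[C@H](C(C)=O)CCC(C)=C1)[C@@H]1CC[C@](C)(O[Si](CC)(CC)CC)[C@H](Br)C1 | intermediate
19 | 1-[(1S,2S)-2-{2-[(1R,3R,4S)-3-bromo-4-methyl-4-(triethylsilyloxy)cyclohexyl]prop-2-en-1-yl}-4-methylcyclohex-3-en-1-yl]ethan-1-one | C=C(C[C@@H]1[C@@H](C(C)=O)CCC(C)=C1)[C@@H]1CC[C@](C)(O[Si](CC)(CC)CC)[C@H](Br)C1 | intermediate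
20 | {[(1S,2R,4R)-2-bromo-1-methyl-4-(3-[(1S,6S)-3-methyl-6-(prop-1-en-2-yl)cyclohex-2-en-1-yl]prop-1-en-2-yl)cyclohexyl]oxy}triethylsilane | C=C(C[C@@H]1[C@@H](C(C)=C)CCC(C)=C1)[C@@H]1CC[C@](C)(O[Si](CC)(CC)CC)[C@H](Br)C1 | intermediate
21 | {[(1S,2R,4R)-2-bromo-1-methyl-4-(3-[(1R,2R,3S,6S)-6-methyl-3-(prop-1-en-2-yl)-7-oxabicyclo[4.1.0]heptan-2-yl]prop-1-en-2-yl)cyclohexyl]oxy}triethylsilane | C=C(C[C@@H]1[C@@H](C(C)=C)CC[C@]2(C)O[C@H]12)[C@@H]1CC[C@](C)(O[Si](CC)(CC)CC)[C@H](Br)C1 | intermediate
22 | (1R,2R,3R,4S)-3-{2-[(1R,3R,4S)-3-bromo-4-methyl-4-(triethylsilyloxy)cyclohexyl]prop-2-en-1-yl}-1-methyl-4-(prop-1-en-2-yl)cyclohexane-1,2-diol | C=C(C[C@@H]1[C@@H](C(=C)C)CC[C@@](C)(O)[C@@H]1O)[C@@H]1CC[C@](C)(O[Si](CC)(CC)CC)[C@H](Br)C1 | intermediate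
23 | (1R,2R,3R,4S)-3-{2-[(1R,3R,4S)-3-bromo-4-hydroxy-4-methylcyclohexyl]prop-2-en-1-yl}-1-methyl-4-(prop-1-en-2-yl)cyclohexane-1,2-diol | C=C(C[C@@H]1[C@@H](C(=C)C)CC[C@@](C)(O)[C@@H]1O)[C@@H]1CC[C@](C)(O)[C@H](Br)C1 | target

## Step count and least certain steps

Total: 16 steps. Longest linear sequence: 15 steps (steps 1–7 and 9–16); step 8 is a one-step branch.

**Step 9 (key step).** The ene coupling may lose branched regioselectivity because the alkyne is branched at the propargylic carbon. The skipped diene may also be isomerised or bound as a chelate at ruthenium, and a linear ene isomer would be carried into the cycloaddition as an inseparable regioisomeric adduct. Fallback, setting out from alkyne 10 and returning at triene 15: Markovnikov hydration ((Ph3P)AuNTf2, MeOH/H2O) should give the methyl ketone 1-[(1R,3R,4S)-3-bromo-4-methyl-4-(triethylsilyloxy)cyclohexyl]ethan-1-one F1. Kinetic enolisation on the methyl side (KN(SiMe3)2, PhNTf2, −78 °C) gives the enol triflate F2. Stille allylation (Pd(PPh3)4, LiCl, allyltributylstannane) gives the skipped diene F3, in which the branched connectivity at C-x2 is fixed by construction. Cross-metathesis of its monosubstituted alkene with but-3-en-2-one (second-generation Hoveyda–Grubbs catalyst) gives the (E)-enone F4, and Wittig methylenation gives triene 15. Triene 15 is then isolated and taken alone through the Et2AlCl cycloaddition with 13 to reach 16.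

**Step 1.** Facial control at the enamine may be incomplete, and the α-bromoketone may racemise by enolisation or bromide exchange before step 2. Fallback, setting out from 1 and returning at 2: enantioselective deprotonation with a C2-symmetric chiral lithium amide (lithium bis[(R)-1-phenylethyl]amide or its antipode, Me3SiCl present, THF, −78 °C) gives the silyl enol ether ethyl (1S)-4-(trimethylsilyloxy)cyclohex-3-ene-1-carboxylate F5. Its bromination with N-bromosuccinimide at −78 °C by axial attack should return 2 as the (1S,3R) isomer. The C3 configuration is then relayed from a carbon stereocentre instead of being set by a catalyst on a labile ketone.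

**Step 4.** Ketene dimerisation or oligomerisation may compete, the hindered tertiary hydroxyl may fail to capture the activated acyl group, or the unreactive epimer may not enter the ketene manifold, so that convergence at C-b4 is lost. Fallback, setting out from 3 and returning at 10: silylation (Et3SiOTf, 2,6-lutidine) gives the ester F6, and reduction with i-Bu2AlH at −78 °C gives the aldehyde F7. F7 is equilibrated at C1 with DBU, where only a modest preference for the all-equatorial epimer is expected. Ohira–Bestmann homologation then gives 10 together with its C4 epimer F8, which is removed by chromatography.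

**Step 14.** The substrate's own facial bias (away from the side chain) may override the catalyst, and the dioxirane may also oxidise the 1,1-disubstituted alkenes. Fallback, setting out from trans ketone 19 and returning at 22: peracid epoxidation before the Wittig reaction (m-chloroperoxybenzoic acid, NaHCO3, CH2Cl2, 0 °C), where only one 1,1-disubstituted alkene competes, gives the epoxy ketone cis to the side chain F9 and its diastereomer trans to the side chain F10. Wittig methylenation of the mixture gives 21 and its epoxide diastereomer F11. Both are hydrolysed under the step 15 conditions, relying on trans-diaxial opening of either epoxide (at C-a2 for 21, at C-a1 for F11) to converge on 22.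

## Further compounds

F1 | step 9 | 1-[(1R,3R,4S)-3-bromo-4-methyl-4-(triethylsilyloxy)cyclohexyl]ethan-1-one | CC(=O)[C@@H]1CC[C@](C)(O[Si](CC)(CC)CC)[C@H](Br)C1
F2 | step 9 | 1-[(1R,3R,4S)-3-bromo-4-methyl-4-(triethylsilyloxy)cyclohexyl]ethenyl trifluoromethanesulfonate | C=C(OS(=O)(=O)C(F)(F)F)[C@@H]1CC[C@](C)(O[Si](CC)(CC)CC)[C@H](Br)C1
F3 | step 9 | {[(1S,2R,4R)-2-bromo-1-methyl-4-(penta-1,4-dien-2-yl)cyclohexyl]oxy}triethylsilane | C=CCC(=C)[C@@H]1CC[C@](C)(O[Si](CC)(CC)CC)[C@H](Br)C1
F4 | step 9 | (3E)-6-[(1R,3R,4S)-3-bromo-4-methyl-4-(triethylsilyloxy)cyclohexyl]hepta-3,6-dien-2-one | CC(=O)/C=C/CC(=C)[C@@H]1CC[C@](C)(O[Si](CC)(CC)CC)[C@H](Br)C1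
F5 | step 1 | ethyl (1S)-4-(trimethylsilyloxy)cyclohex-3-ene-1-carboxylate | CCOC(=O)[C@H]1CCC(O[Si](C)(C)C)=CC1
F6 | step 4 | ethyl (3R,4S)-3-bromo-4-methyl-4-(triethylsilyloxy)cyclohexane-1-carboxylate (mixture of C1 epimers) | CCOC(=O)C1CC[C@](C)(O[Si](CC)(CC)CC)[C@H](Br)C1
F7 | step 4 | (3R,4S)-3-bromo-4-methyl-4-(triethylsilyloxy)cyclohexane-1-carbaldehyde (mixture of C1 epimers) | O=CC1CC[C@](C)(O[Si](CC)(CC)CC)[C@H](Br)C1
F8 | step 4 | {[(1S,2R,4S)-2-bromo-4-ethynyl-1-methylcyclohexyl]oxy}triethylsilane | C#C[C@H]1CC[C@](C)(O[Si](CC)(CC)CC)[C@H](Br)C1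
F9 | step 14 | 1-[(1R,2R,3S,6S)-2-{2-[(1R,3R,4S)-3-bromo-4-methyl-4-(triethylsilyloxy)cyclohexyl]prop-2-en-1-yl}-6-methyl-7-oxabicyclo[4.1.0]heptan-3-yl]ethan-1-one | C=C(C[C@@H]1[C@@H](C(C)=O)CC[C@]2(C)O[C@H]12)[C@@H]1CC[C@](C)(O[Si](CC)(CC)CC)[C@H](Br)C1
F10 | step 14 | 1-[(1S,2R,3S,6R)-2-{2-[(1R,3R,4S)-3-bromo-4-methyl-4-(triethylsilyloxy)cyclohexyl]prop-2-en-1-yl}-6-methyl-7-oxabicyclo[4.1.0]heptan-3-yl]ethan-1-one | C=C(C[C@@H]1[C@@H](C(C)=O)CC[C@@]2(C)O[C@@H]12)[C@@H]1CC[C@](C)(O[Si](CC)(CC)CC)[C@H](Br)C1
F11 | step 14 | {[(1S,2R,4R)-2-bromo-1-methyl-4-(3-[(1S,2R,3S,6R)-6-methyl-3-(prop-1-en-2-yl)-7-oxabicyclo[4.1.0]heptan-2-yl]prop-1-en-2-yl)cyclohexyl]oxy}triethylsilane | C=C(C[C@@H]1[C@@H](C(C)=C)CC[C@@]2(C)O[C@@H]12)[C@@H]1CC[C@](C)(O[Si](CC)(CC)CC)[C@H](Br)C1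
A1 | alternative 1 | (2R,5S,6R)-6-{2-[(1R,3R,4S)-3-bromo-4-methyl-4-(triethylsilyloxy)cyclohexyl]prop-2-en-1-yl}-2-methyl-5-(prop-1-en-2-yl)-2-(triethylsilyloxy)cyclohexan-1-one | C=C(C[C@@H]1[C@@H](C(=C)C)CC[C@@](C)(O[Si](CC)(CC)CC)C1=O)[C@@H]1CC[C@](C)(O[Si](CC)(CC)CC)[C@H](Br)C1
A2 | alternative 1 | (2R,5S)-2-methyl-5-(prop-1-en-2-yl)-2-(triethylsilyloxy)cyclohexan-1-one | C1[C@@H](C(=C)C)CC[C@@](C)(O[Si](CC)(CC)CC)C1=O
A3 | alternative 1 | 2-{1-[(1R,3R,4S)-3-bromo-4-methyl-4-(triethylsilyloxy)cyclohexyl]ethenyl}-4,4,5,5-tetramethyl-1,3,2-dioxaborolane | C=C(B1OC(C)(C)C(C)(C)O1)[C@@H]1CC[C@](C)(O[Si](CC)(CC)CC)[C@H](Br)C1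
A4 | alternative 1 | dimethylmethyleneiminium iodide | C[N+](C)=C.[I-]
A5 | alternative 2 | ring B cyclohexenyl silyl enol ether with a ketone at C-x2 | O=C(C[C@@H]1[C@@H](C(=C)C)CC[C@@](C)(O[Si](CC)(CC)CC)[C@@H]1O[Si](CC)(CC)CC)[C@@H]1CCC(O[Si](C(C)C)(C(C)C)C(C)C)=CC1
A6 | alternative 2 | ring A vinyl ketone, 1-[(1R,2R,3R,6S)-3-methyl-6-(prop-1-en-2-yl)-2,3-bis(triethylsilyloxy)cyclohexyl]but-3-en-2-one | C=CC(=O)C[C@@H]1[C@@H](C(=C)C)CC[C@@](C)(O[Si](CC)(CC)CC)[C@@H]1O[Si](CC)(CC)CC
A7 | alternative 2 | 2-(triisopropylsilyloxy)buta-1,3-diene | C=CC(=C)O[Si](C(C)C)(C(C)C)C(C)C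
A8 | alternative 3 | ring A cyclohexene imide with C-a1 acetate, C-a5 isopropenyl and a C-a2=C-a3 alkene | O=C(N1CCOC1=O)[C@@H]1[C@@H](C(=C)C)CC=C(C)[C@@H]1OC(C)=O
A9 | alternative 3 | (1E)-2-methylbuta-1,3-dien-1-yl acetate | CC(=O)O/C=C(\C)C=C
A10 | alternative 3 | 3-[(2E)-4-methylpenta-2,4-dienoyl]-1,3-oxazolidin-2-one | C=C(C)/C=C/C(=O)N1CCOC1=O
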